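Decide first to count the lost solid in molarity, not in percent.

| flask | solid substrate | solid reagent | remark | time |
|---|---|---|---|---|
| cedar | 0.18 M | 2 equiv | run made earlier |  |
| alder | 0.27 M | 2 equiv | run made earlier |  |
| elm | 0.36 M | 3 equiv | run made earlier |  |
| flask | 0.36 M | 2.00 equiv |  | 10 min |

| run | time / min | product / % | solid substrate / % |
|---|---|---|---|
| cedar | 1.33 | 0 | 94.1 |
| cedar | 2.50 | 1.6 | 91.1 |
| cedar | 4.00 | 2.1 | 86.5 |
| cedar | 5.00 | 4.4 | 85.0 |
| cedar | 6.00 | 4.9 | 80.8 |
| alder | 0.500 | 0 | 98.4 |
| alder | 1.50 | 0.3 | 95.2 |
| alder | 3.00 | 0.6 | 91.9 |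
| alder | 4.00 | 1.5 | 91.2 |
| alder | 6.00 | 3.4 | 88.2 |
| elm | 1.33 | 0 | 97.2 |
| elm | 2.50 | 0.8 | 95.5 |
| elm | 4.00 | 1.3 | 93.4 |
| elm | 5.00 | 1.3 | 91.2 |
| elm | 6.00 | 1.9 | 90.2 |

(standard deviation of a reading: 0.5 percentage points)

- the species that holds most of what was charged as solid substrate, at 10 min (product / solid substrate)
- the largest share itself, whichever of these holds it, in percent of the solid substrate charged

At 6.00 min the cedar run has lost 0.0346 M of solid substrate, the alder run 0.0319 M and the elm run 0.0353 M. Yet the elm run holds twice the cedar charge of solid substrate, and it has 3 equiv of solid reagent. So in these runs the molar loss is nearly equal, a roughly zero-order loss.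

Take the elm rate, since elm has your charge of solid substrate: 0.00588 M min⁻¹. For your flask, 61.2 min is the solid lifetime, the charge divided by that rate. Set it against the asked 10 min. Their ratio, 0.163, is my estimate of the share lost, so I expect 83.7% still solid. The share lost stands below the share kept, and product can come from the lost share and from nothing else charged, so I expect solid substrate to lead.

The forecast says solid substrate at 85%, between 82% and 88%, and its ground is “The flask should therefore behave like elm”.

The flask gives solid substrate at 87.3%, and product 5.98%. It lost 12.7%, not my 16.3%.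

    solid substrate ⇌ dissolved substrate, rate k1*(cs1 - [dissolved substrate]) while solid is left; crystals form when [dissolved substrate] > cs1 (solubility = 37.0 mM, k = 0.00420 s⁻¹)
    dissolved substrate + coupling partner → product (k = 0.0200 M⁻¹ s⁻¹)
    solid reagent ⇌ coupling partner, rate k3*(cs3 - [coupling partner]) while solid is left; crystals form when [coupling partner] > cs3 (solubility = 0.270 M, k = 0.00530 s⁻¹)
    coupling partner → decomposed reagent (k = 0.00780 s⁻¹)
    coupling partner ⇌ dormant form (K = 0.430, k = 0.0130 s⁻¹)

Now take the neighbour flask, with 5.00 equiv of solid reagent. Reckoned from the same charge of solid substrate and the same elm rate, its solid lifetime is still 61.2 min. At 10 min the reckoning therefore gives 83.7% again, the figure it gave for your flask. The neighbour flask shows 87.3% solid and 5.98% product, as your flask does. Its solid reagent stands at 67.7% of its own charge, against 19.4% in your flask.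

The readings are calculated with made-up constants, and the scatter is random.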